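## Analysis of the target

The target is a C25 bicyclic terpenoid: a trans-decalin (rings A and B, C1–C10; gem-dimethyl on C4, methyls on C8 and C10) whose C9 carries the chain C11–C15, which ends in a 4-methylbut-2-enolide (C16 = CH–O, C17 = C–CH3, C18 = CH, C19 = C=O). Five stereocentres sit on the decalin: 5α-H, 10β-CH3, 9β-chain, and the equatorial 6α- and 8α-hydroxyls, with the 8β-methyl axial and syn to the C10 methyl. Two more form a remote pair, 15S and 16S, with O15 and the ring oxygen on C16 syn across the C15–C16 bond; the C13=C14 alkene is E. At least five bonds separate C15 from the nearest ring stereocentre, so C15 has to be set by a reagent, while C16 can be relayed from C15. The butenolide is the most fragile part: its C16–H is removed by base, which leads to epimerisation or to a 2-oxyfuran. The C15 alcohol is allylic and ionises under acid, and the tertiary C8 alcohol can dehydrate. The difficulty is that the carbon skeleton needs strong bases, hydrides and organometallic reagents, none of which the butenolide tolerates. The plan rests on the fact that ring C16–C19, with its ring oxygen and the C17 methyl, is the oxidised form of a 2-alkyl-3-methylfuran. A furan carrying silicon on C19 is flat, base-stable, and on photooxygenation places the carbonyl on C19 and an oxygen on C16.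

## Retrosynthetic reasoning

**Target 24 to bis-silyl ether 23 (O6–Si and O15–Si).** The last operation is only the cleavage of two silyl ethers under buffered acidic fluoride. Nothing basic touches the finished butenolide.

**Butenolide 23 to hydroxybutenolide 20 (C16–H).** The C16–H bond is made last among the skeletal features, by hydride addition to the C16 carbonyl of the ring-opened form of 20. Cutting here lets the existing C15 centre, with its bulky silyl ether, direct the new one (Felkin–Anh, 15,16-syn). It also delays the appearance of the epimerisable C16–H to the penultimate step. The forward step must add hydride 1,2, avoid conjugate reduction, and close the lactone under acid.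

**Hydroxybutenolide 20 to silylfuran 17 (C16–O and C19=O).** Both oxygen atoms are removed, which returns the aromatic furan. Every C–C bond of the chain can then be made while C16–C19 is an arene that ignores bases, hydrides, organozinc reagents and palladium. Silicon on C19 decides which α-carbon becomes the carbonyl. The forward step must oxidise the furan and leave C13=C14 alone.

**Furan 17 back to propargylic alcohol 13 through 16 and 15 (C13–CH3, then C13–I and C14–H).** The E-trisubstituted alkene is traced to an alkyne by anti addition of H and CH3. A carbonyl olefination of a methyl ketone was not chosen, because there CH3 and CH2 differ too little. Here the geometry follows from intramolecular hydride delivery in 14 and from a stereoretentive cross-coupling.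

**Propargylic alcohol 13 to alkyne 7 and aldehyde 11 (C14–C15).** This is the convergent cut and the one that sets C15. An alkynyl nucleophile adding to aldehyde 11 only has to tell H from the furyl group. Reducing a C15 ketone would instead ask a reagent to tell a furyl group from an alkenyl or alkynyl group, two unsaturated substituents of similar demand.

**Aldehyde 11 to aldehyde 8 (C19–Si).** Silicon is put on the small aldehyde, where C19–H is the only acidic ring position. On a late intermediate the C15–H (allylic, furylic and α to oxygen) would compete.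

**Alcohol 7 to enyne 5 through epoxide 6 (C8–O, C8–CH3).** The tertiary carbinol comes from the exocyclic alkene by α-face epoxidation and hydride opening at the methylene carbon. This has to precede the arrival of the furan, which a peracid would destroy.

**Enyne 5 to diol 1 through 3 and 2.** The alkyne carbons C13 and C14 are the carbonyl and methyl carbons of methyl ketone 2, and 2 is diol 1 minus its two vinyl carbons. Diol 1 supplies both rings, C5, C6, C9 and C10, the 6α-oxygen and C11–C13, so no C–H oxidation at C6 is needed.

## Alternatives that were turned down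

**Alternative 1:** The decalin is disconnected into an acyclic polyene. A class-two terpene cyclase (a drimenyl diphosphate synthase) with a phosphatase would convert (2E,6E)-farnesyl diphosphate A1 into drimenol A2, closing rings A and B, setting C5, C9 and C10, and leaving a C7=C8 alkene.
- For: two rings and three stereocentres arise in one catalytic step from an achiral precursor with complete enantiocontrol, and the supply does not depend on a plant labdane. On bond economy for the ring system it is stronger than the chosen route, which builds no ring at all.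
- Against: A2 has no oxygen at C6 or C8. Turning the alkene into the 6α,8α-diol needs allylic oxidation to the 7-en-6-one, epoxidation, reductive epoxide opening, and reduction of the C6 ketone to the equatorial alcohol. That reduction runs against the preference of hydride for α-face attack, which gives the axial 6β-ol. C11 must then be extended by three carbons, and the enzyme has to be produced.
- Comparison: the chosen route obtains the oxygenation pattern and C11–C13 with its starting material and spends its steps on C15, C16 and the butenolide, where the real difficulty lies.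

**Alternative 2:** Ring B is disconnected at C6–C7. Me2AlCl would activate the C6 aldehyde of the monocyclic ring-A aldehyde A3, and a type-two carbonyl-ene reaction of its isopropenyl group would give A4, the ethylene ketal of ketone 2.
- For: one step forms ring B, the C6 carbinol and the exocyclic alkene; a chair transition state should favour the 6α-alcohol; the route is fully synthetic and open to ring analogues. On that flexibility it is stronger than the chosen route.
- Against: A3 must already carry C5, C9 and C10, two of them adjacent and one quaternary, which means a long enantioselective sequence before the key step.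
- Comparison: the product A4 is a protecting-group step away from compound 2, which the chosen route reaches in one step from 1. The alternative therefore arrives at the same point much later.

**Alternative 3:** Both rings are disconnected at C5–C10 and C8–C9. A protonated B-(o-tolyl)oxazaborolidine (diphenylprolinol-derived, triflimide salt) would catalyse the intramolecular Diels–Alder reaction of silyloxydiene–enal A5 to the trans-fused adduct A6.
- For: two rings and four stereocentres (C5, C8, C9, C10) form in one catalytic asymmetric step, and the enol ether marks C6 for oxygen. On convergence it is stronger than the chosen route.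
- Against: the C5–C10 bond joins a diene terminus next to the quaternary C4 to a fully substituted dienophile carbon, and a β,β-disubstituted enal is a weak dienophile even when activated. The silyl dienol ether is exposed to a strong Lewis acid. C8 emerges as a methine, so the tertiary 8α-alcohol needs dehydrogenation to the 7-en-6-one, epoxidation, reductive opening to a retro-aldol-prone β-hydroxy ketone, and an equatorial-selective reduction. C11 still lacks three carbons.
- Comparison: it is longer and has two uncertain operations before the side chain begins. The chosen route has one demanding step, at the end, on a substrate reached by standard reactions.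

Key step: step 11

Assumption: (+)-larixol, the 6α-hydroxylabdane of larch oleoresin, is taken as a purchasable chiral-pool compound whose C5, C6, C9 and C10 configurations are those of the target.

## Route

Step 1
Reactants: 1 (+)-larixol
Product: 2 methyl ketone (decalin with 6α-OH, exocyclic C8=CH2 and a 3-oxobutyl chain on C9)
Conditions: KMnO4, MgSO4, acetone–H2O, 0 °C → rt
Reagents that add atoms: none
Why: Permanganate cleavage of a tertiary vinyl carbinol: dihydroxylation of the monosubstituted vinyl group, glycol cleavage and oxidative decarboxylation of the α-hydroxy acid excise the two vinyl carbons and leave the methyl ketone. The more hindered 1,1-disubstituted ring alkene and the hindered 6α-hydroxyl should react more slowly, and no ring stereocentre is touched.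

Step 2
Reactants: 2 methyl ketone
Product: 3 6α-triethylsilyl ether of 2
Conditions: Et3SiCl, imidazole, 4-(dimethylamino)pyridine (cat.), DMF, rt
Reagents that add atoms: chlorotriethylsilane, CC[Si](Cl)(CC)CC
Why: Silylation of the equatorial secondary alcohol under non-enolising conditions leaves the ketone alone. The ether keeps O6 from being phosphorylated in step 3 and stays on until the last step.

Step 3
Reactants: 3 silyl ether ketone
Product: 5 enyne (terminal alkyne C13≡C14 on the C11–C12 link; 6α-OSiEt3; exocyclic C8=CH2), via enol diethyl phosphate 4 (not isolated)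
Conditions: LiN(iPr)2, THF, −78 °C; ClP(O)(OEt)2, −78 °C → rt; then LiN(iPr)2 (excess), −78 °C → rt; aq. NH4Cl
Reagents that add atoms: none
Why: Kinetic deprotonation at the methyl group, O-phosphorylation to the terminal enol phosphate and base-induced β-elimination of diethyl phosphate give the 1-alkyne (enol phosphate route from methyl ketones). Excess amide holds the product as its acetylide, which suppresses isomerisation to an allene.

Step 4
Reactants: 5 enyne
Product: 6 8α-spiro-epoxide (oxygen α on C8, epoxide CH2 β)
Conditions: mCPBA, NaHCO3, CH2Cl2, 0 °C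
Reagents that add atoms: 3-chloroperoxybenzoic acid, OOC(=O)c1cccc(Cl)c1
Why: Prilezhaev epoxidation; the electron-rich 1,1-disubstituted alkene reacts far faster than the terminal alkyne. The peracid should approach C8 from the α-face because the β-face is screened by the axial C10 methyl in a 1,3-relationship, which places oxygen α on C8.

Step 5
Reactants: 6 epoxide
Product: 7 hydroxy alkyne (8α-OH, 8β-CH3, 6α-OSiEt3, terminal alkyne)
Conditions: LiAlH4, THF, 0 °C → rt
Reagents that add atoms: none
Why: SN2 opening of the epoxide by hydride at its unsubstituted CH2 carbon leaves the C8–O bond intact, so the α-oxygen of step 4 becomes the tertiary 8α-hydroxyl and the former methylene becomes the axial 8β-methyl. Isolated alkynes and silyl ethers are inert to LiAlH4 at this temperature.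

Step 6
Reactants: 8 3-methylfuran-2-carbaldehyde
Product: 11 3-methyl-5-(trimethylsilyl)furan-2-carbaldehyde, via lithium amino alkoxide 9 (not isolated), via C5-silylated lithium amino alkoxide 10 (not isolated)
Conditions: lithium N-methylpiperazide (from N-methylpiperazine, n-BuLi), THF, −78 °C; n-BuLi, −78 → −20 °C; Me3SiCl, −78 °C → rt; aq. NH4Cl
Reagents that add atoms: chlorotrimethylsilane, C[Si](C)(C)Cl
Why: α-Amino alkoxide directed metalation: the amide adds to the aldehyde and masks it, butyllithium removes the only ring α-hydrogen, and silylation followed by aqueous collapse of the hemiaminal returns the aldehyde. The ring position next to the masked aldehyde is blocked by the methyl group, so no regiochemical choice on the ring remains.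

Step 7
Reactants: 7 hydroxy alkyne; 11 silylated furan aldehyde
Product: 13 (15S)-propargylic alcohol (C15 carbinol between the 3-methyl-5-trimethylsilylfuran-2-yl group and the C14≡C13 alkyne), via alkynyl(methyl)zinc 12 (not isolated)
Conditions: Me2Zn (3 equiv), (S,S)-ProPhenol [2,6-bis({(2S)-2-[hydroxy(diphenyl)methyl]pyrrolidin-1-yl}methyl)-4-methylphenol] (20 mol %), Ph3P=O (40 mol %), toluene, rt; then 11 (2 equiv), 4 °C
Reagents that add atoms: none
Why: Catalytic enantioselective alkynylzinc addition to a heteroaromatic aldehyde: Me2Zn turns 7 into the alkynylzinc, and the dinuclear zinc complex of the ligand holds aldehyde and alkynyl group in one chiral pocket. The catalyst only has to distinguish H from the furyl group; the (S,S)-ligand is expected to deliver the alkynyl group to the Si face, which gives the 15S carbinol.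

Step 8
Reactants: 13 propargylic alcohol
Product: 15 (Z)-vinyl iodide (iodine on C13, cis to C15; H on C14), via cyclic vinylalanate 14 (not isolated)
Conditions: NaAlH2(OCH2CH2OMe)2 (4 equiv), THF, 0 °C → rt; then I2 (excess), THF, −78 → 0 °C; aq. Na2S2O3, Rochelle salt
Reagents that add atoms: iodine, [I][I]
Why: Hydroxyl-directed trans-hydroalumination of a propargylic alcohol: the aluminium hydride bound to O15 delivers hydride to C14 and the metal to C13 within a five-membered alanate, and iodinolysis replaces the C13–Al bond with retention. Iodine therefore sits cis to C15, which fixes the geometry of the later C13=C14 alkene.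

Step 9
Reactants: 15 vinyl iodide
Product: 16 15-O-tert-butyldimethylsilyl ether of 15
Conditions: tBuMe2SiCl, imidazole, DMF, 0 °C → rt
Reagents that add atoms: tert-butyldimethylsilyl chloride, CC(C)(C)[Si](C)(C)Cl
Why: Standard silylation of the secondary allylic alcohol; the tertiary 8α-hydroxyl is too hindered to react with the chloride. The ether later keeps O15 out of the furan oxidation and serves as the large non-chelating group for Felkin–Anh control.

Step 10
Reactants: 16 silylated vinyl iodide
Product: 17 silylfuran (13E alkene with methyl on C13; 15S-OSitBuMe2; furan with CH3 on C17 and SiMe3 on C19; 6α-OSiEt3; 8α-OH)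
Conditions: MeZnCl (4 equiv), Pd(PPh3)4 (5 mol %), THF, rt → 45 °C
Reagents that add atoms: methylzinc chloride, C[Zn]Cl
Why: Negishi cross-coupling; oxidative addition, transmetalation and reductive elimination all proceed with retention at the alkenyl carbon, so methyl takes the place of iodine cis to C15 and the alkene is 13E. The organozinc reagent leaves the silyl ethers, the furan C–Si bond and the tertiary alcohol alone.

Step 11
Reactants: 17 silylfuran
Product: 20 γ-hydroxybutenolide (C19 lactone carbonyl, C16 hemiketal as a pair of equilibrating epimers), via furan endoperoxide 18 (not isolated), via trimethylsilyl keto-enoate 19 (not isolated)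
Conditions: O2, hν (visible), rose bengal (C20H2Cl4I4Na2O5, cat.), THF, −78 °C; then H2O, → rt
Reagents that add atoms: dioxygen, O=O
Why: Energy transfer from the excited dye gives singlet oxygen, which adds suprafacially across C16 and C19 of the electron-rich furan in a [4+2] cycloaddition to give the bicyclic endoperoxide. Silicon then shifts from C19 to the adjacent peroxide oxygen as the O–O bond breaks, a silicon analogue of a Criegee-type migration, which opens the bicycle to the silyl (Z)-4-oxo-2-enoate with C19 at the acid and C16 at the ketone level. Water cleaves the silyl ester and the free acid adds to the C16 ketone (5-exo-trig ring–chain tautomerism), so the lactol ring replaces the furan ring and the ring count does not change. The closest known reaction type is the sensitised photooxygenation of 2-trialkylsilylfurans to γ-hydroxybutenolides. C16 becomes a hemiketal centre that is not controlled and need not be, since both epimers interconvert through the open keto acid and converge in step 12; C15 is untouched. Which carbon becomes the carbonyl is fixed by the position of silicon. Selectivity over the C13=C14 alkene rests on the much higher rate of furans than of trisubstituted alkenes toward singlet oxygen at −78 °C and on stopping after one equivalent is taken up. The O15 silyl ether keeps the carbinol from forming a pyranone, and no base is present.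

Step 12
Reactants: 20 γ-hydroxybutenolide
Product: 23 (15S,16S)-butenolide bis-silyl ether, via ring-opened keto carboxylate 21 (not isolated), via hydroxy carboxylate 22 (not isolated)
Conditions: NaBH4, CeCl3·7H2O, MeOH, −78 → −30 °C; then aq. citric acid (pH 4), 0 °C → rt
Reagents that add atoms: none
Why: Luche reduction: in the basic medium 20 opens to the keto carboxylate, and cerium-assisted borohydride adds 1,2 to the C16 ketone. In the Felkin–Anh arrangement the bulky, non-chelating O15 silyl ether stands anti to the incoming hydride, which should give the 15,16-syn alcohol (16S). Mild acid then closes the (Z)-γ-hydroxy acid to the butenolide without any base that could epimerise C16.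

Step 13
Reactants: 23 butenolide bis-silyl ether
Product: 24 target
Conditions: HF·pyridine, pyridine, THF, 0 °C → rt
Reagents that add atoms: none
Why: Fluoride-mediated cleavage of both silyl ethers under buffered, weakly acidic conditions. No base is present, so the C16–H of the butenolide, the allylic C15 alcohol and the E-alkene are expected to survive.

## Compound list

1 | (+)-larixol, (13S)-labda-8(17),14-diene-6α,13-diol | C=C[C@@](C)(O)CC[C@@H]1[C@@]2(C)CCCC(C)(C)[C@@H]2[C@@H](O)CC1=C | starting material
2 | methyl ketone: 6α-hydroxy decalin with exocyclic C8=CH2 and 3-oxobutyl chain on C9 | CC(=O)CC[C@@H]1[C@@]2(C)CCCC(C)(C)[C@@H]2[C@@H](O)CC1=C | intermediate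
3 | 6α-triethylsilyl ether of 2 | CC(=O)CC[C@@H]1[C@@]2(C)CCCC(C)(C)[C@@H]2[C@@H](O[Si](CC)(CC)CC)CC1=C | intermediate
4 | terminal enol diethyl phosphate of 3 | C=C(OP(=O)(OCC)OCC)CC[C@@H]1[C@@]2(C)CCCC(C)(C)[C@@H]2[C@@H](O[Si](CC)(CC)CC)CC1=C | intermediate
5 | enyne: 9β-(but-3-ynyl) decalin, 6α-OSiEt3, exocyclic C8=CH2 | C#CCC[C@@H]1[C@@]2(C)CCCC(C)(C)[C@@H]2[C@@H](O[Si](CC)(CC)CC)CC1=C | intermediate
6 | 8α-spiro-epoxide of 5 (O α, CH2 β on C8) | C#CCC[C@@H]1[C@@]2(C)CCCC(C)(C)[C@@H]2[C@@H](O[Si](CC)(CC)CC)C[C@]13CO3 | intermediate
7 | hydroxy alkyne: 8α-OH, 8β-CH3, 6α-OSiEt3, 9β-(but-3-ynyl) | C#CCC[C@@H]1[C@@]2(C)CCCC(C)(C)[C@@H]2[C@@H](O[Si](CC)(CC)CC)C[C@@]1(C)O | intermediate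
8 | 3-methylfuran-2-carbaldehyde | Cc1ccoc1C=O | starting material
9 | lithium α-(4-methylpiperazin-1-yl) alkoxide of 8 | [Li+].Cc1ccoc1C([O-])N1CCN(C)CC1 | intermediate
10 | C5-trimethylsilyl derivative of 9 | [Li+].Cc1cc([Si](C)(C)C)oc1C([O-])N1CCN(C)CC1 | intermediate
11 | 3-methyl-5-(trimethylsilyl)furan-2-carbaldehyde | Cc1cc([Si](C)(C)C)oc1C=O | intermediate
12 | alkynyl(methyl)zinc of 7 (O8 as methylzinc alkoxide) | C[Zn]C#CCC[C@@H]1[C@@]2(C)CCCC(C)(C)[C@@H]2[C@@H](O[Si](CC)(CC)CC)C[C@@]1(C)O[Zn]C | intermediate
13 | (15S)-propargylic alcohol: 1-[3-methyl-5-(trimethylsilyl)furan-2-yl]alk-2-yn-1-ol joined through C12–C11 to C9 of the 6α-OSiEt3, 8α-OH decalin | Cc1cc([Si](C)(C)C)oc1[C@@H](O)C#CCC[C@@H]1[C@@]2(C)CCCC(C)(C)[C@@H]2[C@@H](O[Si](CC)(CC)CC)C[C@@]1(C)O | intermediate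
14 | cyclic sodium vinylalanate (O15–Al–C13 five-membered ring; tertiary hydroxyl drawn free) | [Na+].COCCO[Al-]1(OCCOC)O[C@H](c2oc([Si](C)(C)C)cc2C)C=C1CC[C@@H]1[C@@]2(C)CCCC(C)(C)[C@@H]2[C@@H](O[Si](CC)(CC)CC)C[C@@]1(C)O | intermediate
15 | (15S,13Z)-13-iodo allylic alcohol | Cc1cc([Si](C)(C)C)oc1[C@@H](O)/C=C(\I)CC[C@@H]1[C@@]2(C)CCCC(C)(C)[C@@H]2[C@@H](O[Si](CC)(CC)CC)C[C@@]1(C)O | intermediate
16 | 15-O-tert-butyldimethylsilyl ether of 15 | Cc1cc([Si](C)(C)C)oc1[C@@H](O[Si](C)(C)C(C)(C)C)/C=C(\I)CC[C@@H]1[C@@]2(C)CCCC(C)(C)[C@@H]2[C@@H](O[Si](CC)(CC)CC)C[C@@]1(C)O | intermediate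
17 | silylfuran: (15S,13E)-15-OSitBuMe2 [3-methyl-5-(trimethylsilyl)furan-2-yl]carbinol of the 6α-OSiEt3, 8α-OH decalin chain | Cc1cc([Si](C)(C)C)oc1[C@@H](O[Si](C)(C)C(C)(C)C)/C=C(\C)CC[C@@H]1[C@@]2(C)CCCC(C)(C)[C@@H]2[C@@H](O[Si](CC)(CC)CC)C[C@@]1(C)O | intermediate
18 | furan endoperoxide (O–O bridge between C16 and C19) | C[Si](C)(C)C12OOC(O1)(C(C)=C2)[C@@H](O[Si](C)(C)C(C)(C)C)/C=C(\C)CC[C@@H]1[C@@]2(C)CCCC(C)(C)[C@@H]2[C@@H](O[Si](CC)(CC)CC)C[C@@]1(C)O | intermediate
19 | trimethylsilyl (Z)-4-oxo-3-methyl-2-enoate (C19 ester, C16 ketone) | C[Si](C)(C)OC(=O)/C=C(C)\C(=O)[C@@H](O[Si](C)(C)C(C)(C)C)/C=C(\C)CC[C@@H]1[C@@]2(C)CCCC(C)(C)[C@@H]2[C@@H](O[Si](CC)(CC)CC)C[C@@]1(C)O | intermediate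
20 | γ-hydroxybutenolide: 16-hydroxy, 15-OSitBuMe2, 6-OSiEt3 (C16 epimers) | CC1=CC(=O)OC1(O)[C@@H](O[Si](C)(C)C(C)(C)C)/C=C(\C)CC[C@@H]1[C@@]2(C)CCCC(C)(C)[C@@H]2[C@@H](O[Si](CC)(CC)CC)C[C@@]1(C)O | intermediate
21 | sodium (Z)-4-oxo-3-methyl-2-enoate, ring-opened form of 20 | [Na+].[O-]C(=O)/C=C(C)\C(=O)[C@@H](O[Si](C)(C)C(C)(C)C)/C=C(\C)CC[C@@H]1[C@@]2(C)CCCC(C)(C)[C@@H]2[C@@H](O[Si](CC)(CC)CC)C[C@@]1(C)O | intermediate
22 | sodium (Z,16S)-4-hydroxy-3-methyl-2-enoate | [Na+].[O-]C(=O)/C=C(C)\[C@H](O)[C@@H](O[Si](C)(C)C(C)(C)C)/C=C(\C)CC[C@@H]1[C@@]2(C)CCCC(C)(C)[C@@H]2[C@@H](O[Si](CC)(CC)CC)C[C@@]1(C)O | intermediate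
23 | (15S,16S)-butenolide, 15-OSitBuMe2, 6-OSiEt3 | CC1=CC(=O)O[C@@H]1[C@@H](O[Si](C)(C)C(C)(C)C)/C=C(\C)CC[C@@H]1[C@@]2(C)CCCC(C)(C)[C@@H]2[C@@H](O[Si](CC)(CC)CC)C[C@@]1(C)O | intermediate
24 | target, CNP0279704.1 | CC1=CC(=O)O[C@@H]1[C@@H](O)/C=C(\C)CC[C@@H]1[C@@]2(C)CCCC(C)(C)[C@@H]2[C@@H](O)C[C@@]1(C)O | target

## Step count and least certain steps

Total step count: 13. Longest linear sequence: 12 steps (1 to 24 through steps 1–5 and 7–13); step 6 is a one-step branch.

**Step 11 (key step).** The most likely failure is competing ene-type oxygenation of the C13=C14 alkene, or interception of the endoperoxide before silicon migrates, which would give mixed peroxidic products. The fallback drops the silicon trigger and uses base-induced collapse of the endoperoxide. It sets out from 7 and 8 and comes back at 20. Aldehyde 8 is used in place of 11 in the chemistry of steps 7 to 10, giving in turn the propargylic alcohol without furan silicon F1, the vinyl iodide without furan silicon F2, its tert-butyldimethylsilyl ether F3 and the 2-alkyl-3-methylfuran F4. Photooxygenation of F4 (O2, hν, rose bengal (C20H2Cl4I4Na2O5), iPr2NEt, CH2Cl2, −78 °C) lets the amine remove the only bridgehead hydrogen of the endoperoxide, on C19. Kornblum–DeLaMare fragmentation then gives 20 with the same regiochemistry.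

**Step 7.** Two things may go wrong: weak enantioface discrimination or slow alkynyl transfer, because the tertiary zinc alkoxide of 7 may disturb the dinuclear catalyst and 7 is the limiting partner; and the sense of induction, which is specified by analogy with aryl aldehydes and should be confirmed by Mosher ester analysis, the antipodal ligand being the remedy. The fallback sets out from 7 and 11 and comes back at 13. The dilithio derivative of 7 (n-BuLi, THF, −78 °C) is added to 11 to give the C15-epimeric propargylic alcohols F5, and MnO2 gives the furyl ynone F6. Corey–Bakshi–Shibata reduction with (R)-2-methyl-CBS-oxazaborolidine [(3aR)-1-methyl-3,3-diphenyltetrahydro-1H,3H-pyrrolo[1,2-c][1,3,2]oxazaborole] and catecholborane follows. With the furyl group as the large substituent and the linear alkynyl group as the small one, this should give the 15S alcohol 13.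

**Step 8.** The risk is loss of regiocontrol in the hydroalumination (hydride delivered to C13), or electrophilic iodination or ipso-desilylation of the furan during the quench. The fallback builds the alkene by syn-carbometalation and sets out from 7 and 11, coming back at 17. Alkyne 7 is carboaluminated (AlMe3, Cp2ZrCl2 cat., CH2Cl2, 0 °C → rt) to the (E)-alkenyl(dimethyl)alane F7, which is added to 11 to give the C15-epimeric allylic alcohols F8. MnO2 gives the enone F9, and reduction with the same (R)-oxazaborolidine and catecholborane should give the (15S)-allylic alcohol F10. Silylation as in step 9 gives 17. The weakness of this fallback is that the reduction must tell a furyl from an alkenyl group.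

**Step 12.** Felkin–Anh control may be eroded if cerium chelates O15, or the silyl group may migrate from O15 to the new C16 alkoxide. The fallback is a recycling loop that sets out from the unwanted epimer and comes back at 20. The (16R)-epimer of 23 F11 is separated and converted with iPr3SiOSO2CF3 and Et3N into the 2-(triisopropylsilyloxy)furan F12. Sensitised photooxygenation of F12 as in step 11 returns 20 for another reduction.

**Step 4.** The risk is peracid attack from the β-face, which would give the C8 epimer. The fallback uses a bulkier oxidant and sets out from 5, coming back at 6. Dihydroxylation (OsO4 cat., N-methylmorpholine N-oxide, acetone–H2O), which reacts with the alkene much faster than with the alkyne and should be more face-selective, gives the 8α-hydroxy-8β-hydroxymethyl diol F13. Treatment with NaH and 1-(p-toluenesulfonyl)imidazole forms the primary sulfonate F14, which closes to epoxide 6 with the C8–O bond intact.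

## Further compounds

F1 | step 11 | (15S)-propargylic alcohol without furan silicon (C19–H analogue of 13) | Cc1ccoc1[C@@H](O)C#CCC[C@@H]1[C@@]2(C)CCCC(C)(C)[C@@H]2[C@@H](O[Si](CC)(CC)CC)C[C@@]1(C)O
F2 | step 11 | (13Z)-vinyl iodide without furan silicon (C19–H analogue of 15) | Cc1ccoc1[C@@H](O)/C=C(\I)CC[C@@H]1[C@@]2(C)CCCC(C)(C)[C@@H]2[C@@H](O[Si](CC)(CC)CC)C[C@@]1(C)O
F3 | step 11 | 15-O-tert-butyldimethylsilyl ether of F2 | Cc1ccoc1[C@@H](O[Si](C)(C)C(C)(C)C)/C=C(\I)CC[C@@H]1[C@@]2(C)CCCC(C)(C)[C@@H]2[C@@H](O[Si](CC)(CC)CC)C[C@@]1(C)O
F4 | step 11 | 2-alkyl-3-methylfuran (C19–H analogue of 17) | Cc1ccoc1[C@@H](O[Si](C)(C)C(C)(C)C)/C=C(\C)CC[C@@H]1[C@@]2(C)CCCC(C)(C)[C@@H]2[C@@H](O[Si](CC)(CC)CC)C[C@@]1(C)O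
F5 | step 7 | C15-epimeric propargylic alcohols | Cc1cc([Si](C)(C)C)oc1C(O)C#CCC[C@@H]1[C@@]2(C)CCCC(C)(C)[C@@H]2[C@@H](O[Si](CC)(CC)CC)C[C@@]1(C)O
F6 | step 7 | furyl ynone (C15 ketone) | Cc1cc([Si](C)(C)C)oc1C(=O)C#CCC[C@@H]1[C@@]2(C)CCCC(C)(C)[C@@H]2[C@@H](O[Si](CC)(CC)CC)C[C@@]1(C)O
F7 | step 8 | (E)-alkenyl(dimethyl)alane from 7 (O8 as dimethylaluminium alkoxide) | C[Al](C)/C=C(\C)CC[C@@H]1[C@@]2(C)CCCC(C)(C)[C@@H]2[C@@H](O[Si](CC)(CC)CC)C[C@@]1(C)O[Al](C)C
F8 | step 8 | C15-epimeric (13E)-allylic alcohols | Cc1cc([Si](C)(C)C)oc1C(O)/C=C(\C)CC[C@@H]1[C@@]2(C)CCCC(C)(C)[C@@H]2[C@@H](O[Si](CC)(CC)CC)C[C@@]1(C)O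
F9 | step 8 | (13E)-furyl enone (C15 ketone) | Cc1cc([Si](C)(C)C)oc1C(=O)/C=C(\C)CC[C@@H]1[C@@]2(C)CCCC(C)(C)[C@@H]2[C@@H](O[Si](CC)(CC)CC)C[C@@]1(C)O
F10 | step 8 | (15S,13E)-allylic alcohol | Cc1cc([Si](C)(C)C)oc1[C@@H](O)/C=C(\C)CC[C@@H]1[C@@]2(C)CCCC(C)(C)[C@@H]2[C@@H](O[Si](CC)(CC)CC)C[C@@]1(C)O
F11 | step 12 | (15S,16R)-butenolide, 16-epimer of 23 | CC1=CC(=O)O[C@H]1[C@@H](O[Si](C)(C)C(C)(C)C)/C=C(\C)CC[C@@H]1[C@@]2(C)CCCC(C)(C)[C@@H]2[C@@H](O[Si](CC)(CC)CC)C[C@@]1(C)O
F12 | step 12 | 2-(triisopropylsilyloxy)-4-methylfuran derived from F11 | Cc1cc(O[Si](C(C)C)(C(C)C)C(C)C)oc1[C@@H](O[Si](C)(C)C(C)(C)C)/C=C(\C)CC[C@@H]1[C@@]2(C)CCCC(C)(C)[C@@H]2[C@@H](O[Si](CC)(CC)CC)C[C@@]1(C)O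
F13 | step 4 | 8α-hydroxy-8β-hydroxymethyl diol from 5 | C#CCC[C@@H]1[C@@]2(C)CCCC(C)(C)[C@@H]2[C@@H](O[Si](CC)(CC)CC)C[C@@]1(CO)O
F14 | step 4 | primary p-toluenesulfonate of F13 as sodium C8 alkoxide | [Na+].C#CCC[C@@H]1[C@@]2(C)CCCC(C)(C)[C@@H]2[C@@H](O[Si](CC)(CC)CC)C[C@@]1(COS(=O)(=O)c1ccc(C)cc1)[O-]
A1 | alternative 1 | (2E,6E)-farnesyl diphosphate | CC(C)=CCC/C(C)=C/CC/C(C)=C/COP(=O)(O)OP(=O)(O)O
A2 | alternative 1 | drimenol (drim-7-en-11-ol) | OC[C@@H]1[C@@]2(C)CCCC(C)(C)[C@@H]2CC=C1C
A3 | alternative 2 | monocyclic ring-A aldehyde with isopropenyl group on C9 and ketal-protected chain | CC1(CC[C@H]([C@@]2(C)CCCC(C)(C)[C@@H]2C=O)C(C)=C)OCCO1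
A4 | alternative 2 | ethylene ketal of ketone 2 | CC1(CC[C@@H]2[C@@]3(C)CCCC(C)(C)[C@@H]3[C@@H](O)CC2=C)OCCO1
A5 | alternative 3 | acyclic silyloxydiene–enal | O=C/C=C(\C)CCCC(C)(C)/C=C(O[Si](C)(C)C(C)(C)C)/C=C/C
A6 | alternative 3 | trans-fused cycloadduct, 6-[(tert-butyldimethylsilyl)oxy]drim-6-en-11-al | O=C[C@@H]1[C@@]2(C)CCCC(C)(C)[C@@H]2C(O[Si](C)(C)C(C)(C)C)=C[C@@H]1C
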